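Ring C is made last (abietane numbering). This hexasubstituted benzene has para oxygens at C11 and C14 that flank the fusion carbons C9 and C8, the signature of a Dötz benzannulation. A pentacarbonylchromium methoxycarbene attached to C9 of a cyclohexene that already holds the C5 and C10 stereocentres and a C7 silyl ether takes up 3-methylbut-1-yne and one CO ligand. This forms C11–C12, C13–C14 and C14–C8 in one operation and delivers the ring C 4-methoxyphenol with isopropyl at C13. Ring B comes from a copper-catalysed conjugate addition–methylation; C12–OH and the C3 and C7 oxidation levels are adjusted afterwards through the C11/C14 quinone.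

Key step: step 10

Numbering: C1–C3 are the propanoic acid chain (C3 = CO2H), C4 is the isopropenyl carbon, C5–C10 form ring B (C5 bears isopropenyl, C7 the ketone, C10 the methyl group and the chain), and C8, C9, C11–C14 form ring C (C13 bears isopropyl).

Assumption: C7 is drawn as the 7R epimer expected from step 5 (oxygen trans to the C5 isopropenyl group); the 7S epimer would serve equally, because C7 ends as a ketone.

Step 1
Reactants: 1 cyclohex-2-en-1-one
Product: 2 2-iodocyclohex-2-en-1-one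
Conditions: I2, K2CO3, DMAP (cat.), THF–H2O (1:1), rt
Reagents that add atoms: iodine, II
Why: α-Iodination of an enone by amine addition, iodination of the enolate and elimination (Baylis–Hillman-type activation by DMAP) is routine for cyclohex-2-enone and creates no stereocentre.

Step 2
Reactants: 3 tert-butyl(dimethyl)(prop-2-en-1-yloxy)silane; 2 2-iodocyclohex-2-en-1-one
Product: 5 2-[3-(tert-butyldimethylsilyloxy)propyl]cyclohex-2-en-1-one, via alkylborane 4 (not isolated)
Conditions: 3, 9-BBN-H dimer, THF, 0 °C → rt; then 2, PdCl2(dppf) (5 mol%), AsPh3, Cs2CO3, DMF–THF–H2O, rt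
Reagents that add atoms: none
Why: Anti-Markovnikov hydroboration of the terminal alkene followed by B-alkyl Suzuki–Miyaura coupling with the α-iodoenone (oxidative addition to zerovalent palladium, base-assisted transmetalation, reductive elimination) should attach C1–C3 to the future C10 without touching the enone.

Step 3
Reactants: 5 2-[3-(tert-butyldimethylsilyloxy)propyl]cyclohex-2-en-1-one; 6 isopropenylmagnesium bromide (THF solution)
Product: 8 (2R,3S)-2-[3-(tert-butyldimethylsilyloxy)propyl]-2-methyl-3-(prop-1-en-2-yl)cyclohexan-1-one, via bromomagnesium enolate 7 (not isolated)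
Conditions: 6 (1.5 equiv), Cu(OTf)2 (3 mol%), chiral hydroxyalkyl imidazolinium salt (NHC precursor, 4 mol%), Et2O, −30 °C; then MeI (8 equiv), DMPU, −30 °C → rt
Reagents that add atoms: iodomethane, CI
Why: Copper-catalysed asymmetric conjugate addition of a Grignard reagent to an α-substituted cyclohexenone should set C5 under ligand control (the ligand antipode is chosen so that isopropenyl enters the face giving 5S), and the regiodefined magnesium enolate should then be C-methylated anti to the neighbouring isopropenyl group (tandem conjugate addition–enolate alkylation), setting C10 (R) with methyl trans to isopropenyl.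

Step 4
Reactants: 8 (2R,3S)-2-[3-(tert-butyldimethylsilyloxy)propyl]-2-methyl-3-(prop-1-en-2-yl)cyclohexan-1-one
Product: 10 (5S,6R)-6-[3-(tert-butyldimethylsilyloxy)propyl]-6-methyl-5-(prop-1-en-2-yl)cyclohex-2-en-1-one, via trimethylsilyl enol ether 9 (not isolated)
Conditions: TMSOTf, Et3N, CH2Cl2, 0 °C; then Pd(OAc)2 (1.1 equiv), MeCN, rt
Reagents that add atoms: none
Why: Saegusa–Ito oxidation: because C10 is quaternary the ketone can enolise only toward C8, so one silyl enol ether should form, and its palladation and β-hydride elimination should give the C7=C8 enone without touching either stereocentre.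

Step 5
Reactants: 10 (5S,6R)-6-[3-(tert-butyldimethylsilyloxy)propyl]-6-methyl-5-(prop-1-en-2-yl)cyclohex-2-en-1-one
Product: 12 (2R,3S,5R)-2-[3-(tert-butyldimethylsilyloxy)propyl]-5-hydroxy-2-methyl-3-(prop-1-en-2-yl)cyclohexan-1-one, via pinacolboryl ketone 11 (not isolated)
Conditions: B2pin2 (1.1 equiv), CuCl (5 mol%), NaOtBu (10 mol%), Xantphos (5 mol%), MeOH (2 equiv), THF, rt; then NaBO3·4H2O, THF–H2O, rt
Reagents that add atoms: sodium perborate, [Na+].[O-]OB=O
Why: Copper-catalysed conjugate borylation of the enone followed by stereoretentive oxidation of the C–B bond should give the β-hydroxy ketone, the boryl group adding axially to C7 anti to the equatorial C5 isopropenyl group (7R), a configuration that is erased later.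

Step 6
Reactants: 12 (2R,3S,5R)-2-[3-(tert-butyldimethylsilyloxy)propyl]-5-hydroxy-2-methyl-3-(prop-1-en-2-yl)cyclohexan-1-one
Product: 13 (2R,3S,5R)-5-(tert-butyldimethylsilyloxy)-2-[3-(tert-butyldimethylsilyloxy)propyl]-2-methyl-3-(prop-1-en-2-yl)cyclohexan-1-one
Conditions: TBSCl, imidazole, DMF, rt
Reagents that add atoms: tert-butyldimethylsilyl chloride, CC(C)(C)[Si](C)(C)Cl
Why: Imidazole-promoted silylation of a secondary alcohol is mild enough to avoid β-elimination of the aldol-type hydroxy ketone.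

Step 7
Reactants: 13 (2R,3S,5R)-5-(tert-butyldimethylsilyloxy)-2-[3-(tert-butyldimethylsilyloxy)propyl]-2-methyl-3-(prop-1-en-2-yl)cyclohexan-1-one
Product: 15 (3R,5S,6R)-3-(tert-butyldimethylsilyloxy)-6-[3-(tert-butyldimethylsilyloxy)propyl]-6-methyl-5-(prop-1-en-2-yl)cyclohex-1-en-1-yl trifluoromethanesulfonate, via potassium enolate 14 (not isolated)
Conditions: KHMDS, THF, −78 °C; then N-(5-chloropyridin-2-yl)bis(trifluoromethanesulfonyl)imide, −78 °C
Reagents that add atoms: N-(5-chloropyridin-2-yl)bis(trifluoromethanesulfonyl)imide, O=S(=O)(N(c1ccc(Cl)cn1)S(=O)(=O)C(F)(F)F)C(F)(F)F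
Why: Deprotonation is possible only at C8, and O-sulfonylation of the potassium enolate at −78 °C (enol triflate synthesis) should be faster than E1cB loss of the β-silyloxy group.

Step 8
Reactants: 15 (3R,5S,6R)-3-(tert-butyldimethylsilyloxy)-6-[3-(tert-butyldimethylsilyloxy)propyl]-6-methyl-5-(prop-1-en-2-yl)cyclohex-1-en-1-yl trifluoromethanesulfonate
Product: 16 [(3R,5S,6R)-3-(tert-butyldimethylsilyloxy)-6-[3-(tert-butyldimethylsilyloxy)propyl]-6-methyl-5-(prop-1-en-2-yl)cyclohex-1-en-1-yl]trimethylstannane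
Conditions: Me3SnSnMe3, Pd(PPh3)4 (5 mol%), LiCl, THF, 65 °C
Reagents that add atoms: hexamethylditin, C[Sn](C)(C)[Sn](C)(C)C
Why: Palladium-catalysed stannylation of an enol triflate (oxidative addition to zerovalent palladium, chloride-assisted tin-to-palladium transmetalation, reductive elimination; a Stille-type coupling) tolerates silyl ethers and should cope with the hindered C10 neighbour.

Step 9
Reactants: 16 [(3R,5S,6R)-3-(tert-butyldimethylsilyloxy)-6-[3-(tert-butyldimethylsilyloxy)propyl]-6-methyl-5-(prop-1-en-2-yl)cyclohex-1-en-1-yl]trimethylstannane; 17 hexacarbonylchromium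
Product: 20 pentacarbonyl{methoxy[(3R,5S,6R)-3-(tert-butyldimethylsilyloxy)-6-[3-(tert-butyldimethylsilyloxy)propyl]-6-methyl-5-(prop-1-en-2-yl)cyclohex-1-en-1-yl]methylidene}chromium, via alkenyllithium 18 (not isolated), via lithium acylchromate 19 (not isolated)
Conditions: MeLi, THF, −78 → −20 °C; then Cr(CO)6, THF, 0 °C → rt; evaporate; Me3OBF4, CH2Cl2, 0 °C
Reagents that add atoms: trimethyloxonium tetrafluoroborate, C[O+](C)C.F[B-](F)(F)F
Why: Fischer carbene synthesis: tin–lithium exchange should give the alkenyllithium, which adds to a CO ligand of Cr(CO)6 to form the acylchromate (this carbon becomes C11), and O-methylation by the oxonium salt should give the methoxycarbene complex.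

Step 10
Reactants: 20 pentacarbonyl{methoxy[(3R,5S,6R)-3-(tert-butyldimethylsilyloxy)-6-[3-(tert-butyldimethylsilyloxy)propyl]-6-methyl-5-(prop-1-en-2-yl)cyclohex-1-en-1-yl]methylidene}chromium; 21 3-methylbut-1-yne
Product: 23 (5R,6S,8R)-8-(tert-butyldimethylsilyloxy)-5-[3-(tert-butyldimethylsilyloxy)propyl]-4-methoxy-5-methyl-2-(propan-2-yl)-6-(prop-1-en-2-yl)-5,6,7,8-tetrahydronaphthalen-1-ol, via tricarbonylchromium arene complex 22 (not isolated)
Conditions: 21 (2 equiv), THF (0.05 M), 50 °C, sealed tube, Ar; then air, rt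
Reagents that add atoms: none
Why: Thermal loss of one CO from 20 opens a site for the alkyne, which inserts into the Cr=C11 bond with its unsubstituted carbon bonding to C11 (C11–C12) to give a vinylcarbene, and CO insertion then forms C13–C14 and a chromium-bound dienylketene. The closest known reaction type is the Dötz benzannulation of cycloalkenyl(methoxy)carbene chromium complexes with terminal alkynes to fused 4-methoxyphenols. Ring C should close by a six-membered 6π-electrocyclisation of the dienylketene in which the ketene carbon C14 bonds to C8, and the cyclohexadienone so formed tautomerises to the phenol because C8 carries a hydrogen. No stereocentre is created: C5 and C10 are preset and remote from the reacting atoms, and C7 is not touched. The step needs regioselective alkyne insertion, secured sterically by the terminal alkyne (the isopropyl-bearing carbon ends next to the CO-derived C14), and preference for the alkyne over the isopropenyl group, secured because an unactivated 1,1-disubstituted alkene does not insert under these conditions. The zerovalent chromium tricarbonyl fragment left on the new arene in 22 should be stripped by air during work-up.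

Step 11
Reactants: 23 (5R,6S,8R)-8-(tert-butyldimethylsilyloxy)-5-[3-(tert-butyldimethylsilyloxy)propyl]-4-methoxy-5-methyl-2-(propan-2-yl)-6-(prop-1-en-2-yl)-5,6,7,8-tetrahydronaphthalen-1-ol
Product: 24 (5R,6S,8R)-8-(tert-butyldimethylsilyloxy)-5-[3-(tert-butyldimethylsilyloxy)propyl]-5-methyl-2-(propan-2-yl)-6-(prop-1-en-2-yl)-5,6,7,8-tetrahydronaphthalene-1,4-dione
Conditions: PhI(OAc)2 (1.2 equiv), MeCN–H2O (2:1), 0 °C
Reagents that add atoms: water, O
Why: Oxidative demethylation of a 4-methoxyphenol by a hypervalent iodine reagent (ligand exchange at the phenol oxygen, attack of water at C11, loss of methanol from the hemiketal) should give the C11/C14 quinone under nearly neutral conditions that spare both silyl ethers and the isopropenyl group.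

Step 12
Reactants: 24 (5R,6S,8R)-8-(tert-butyldimethylsilyloxy)-5-[3-(tert-butyldimethylsilyloxy)propyl]-5-methyl-2-(propan-2-yl)-6-(prop-1-en-2-yl)-5,6,7,8-tetrahydronaphthalene-1,4-dione
Product: 25 (5R,6S,8R)-8-(tert-butyldimethylsilyloxy)-5-[3-(tert-butyldimethylsilyloxy)propyl]-5-methyl-3-(morpholin-4-yl)-2-(propan-2-yl)-6-(prop-1-en-2-yl)-5,6,7,8-tetrahydronaphthalene-1,4-dione
Conditions: morpholine (3 equiv), Cu(OAc)2 (10 mol%), O2 (balloon), EtOH–THF, rt
Reagents that add atoms: morpholine, C1COCCN1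
Why: Oxidative amination of a quinone: the secondary amine should add in conjugate fashion to C12, the only unsubstituted quinone carbon (β to the C14 carbonyl), and the electron-rich aminohydroquinone should be reoxidised by oxygen to the aminoquinone, all under conditions free of acid.

Step 13
Reactants: 25 (5R,6S,8R)-8-(tert-butyldimethylsilyloxy)-5-[3-(tert-butyldimethylsilyloxy)propyl]-5-methyl-3-(morpholin-4-yl)-2-(propan-2-yl)-6-(prop-1-en-2-yl)-5,6,7,8-tetrahydronaphthalene-1,4-dione
Product: 26 (5R,6S,8R)-8-(tert-butyldimethylsilyloxy)-5-[3-(tert-butyldimethylsilyloxy)propyl]-3-hydroxy-5-methyl-2-(propan-2-yl)-6-(prop-1-en-2-yl)-5,6,7,8-tetrahydronaphthalene-1,4-dione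
Conditions: 1 M aq. NaOH, THF–MeOH, 45 °C, Ar; then aq. NaHSO4 to pH 3
Reagents that add atoms: water, O
Why: Hydrolysis of the vinylogous amide by addition–elimination of hydroxide at C12, driven by formation of the stabilised hydroxyquinone anion (the usual passage from amino- or alkoxyquinones to hydroxyquinones), should proceed in dilute base that leaves silyl ethers and the isopropenyl group untouched.

Step 14
Reactants: 26 (5R,6S,8R)-8-(tert-butyldimethylsilyloxy)-5-[3-(tert-butyldimethylsilyloxy)propyl]-3-hydroxy-5-methyl-2-(propan-2-yl)-6-(prop-1-en-2-yl)-5,6,7,8-tetrahydronaphthalene-1,4-dione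
Product: 27 (5R,6S,8R)-3,8-dihydroxy-5-(3-hydroxypropyl)-5-methyl-2-(propan-2-yl)-6-(prop-1-en-2-yl)-5,6,7,8-tetrahydronaphthalene-1,4-dione
Conditions: HF·pyridine, pyridine–THF, 0 °C → rt
Reagents that add atoms: none
Why: Fluoride-mediated cleavage of both silyl ethers under buffered conditions should avoid base-induced side reactions of the quinone and acid-induced dehydration at C7.

Step 15
Reactants: 27 (5R,6S,8R)-3,8-dihydroxy-5-(3-hydroxypropyl)-5-methyl-2-(propan-2-yl)-6-(prop-1-en-2-yl)-5,6,7,8-tetrahydronaphthalene-1,4-dione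
Product: 28 3-[(1R,2S)-7-hydroxy-1-methyl-4,5,8-trioxo-6-(propan-2-yl)-2-(prop-1-en-2-yl)-1,2,3,4,5,8-hexahydronaphthalen-1-yl]propanoic acid
Conditions: CrO3, aq. H2SO4, acetone, 0 °C
Reagents that add atoms: water, O
Why: Jones oxidation should take the secondary C7 alcohol to the ketone and the primary C3 alcohol through the aldehyde hydrate to the carboxylic acid in one operation, the hydroxyquinone being already at its highest useful oxidation level.

Step 16
Reactants: 28 3-[(1R,2S)-7-hydroxy-1-methyl-4,5,8-trioxo-6-(propan-2-yl)-2-(prop-1-en-2-yl)-1,2,3,4,5,8-hexahydronaphthalen-1-yl]propanoic acid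
Product: 29 3-[(1R,2S)-5,7,8-trihydroxy-1-methyl-4-oxo-6-(propan-2-yl)-2-(prop-1-en-2-yl)-1,2,3,4-tetrahydronaphthalen-1-yl]propanoic acid (CNP0198818.2)
Conditions: Na2S2O4, EtOAc–H2O (degassed), rt, Ar
Reagents that add atoms: none
Why: Dithionite should reduce the quinone selectively to the hydroquinone (two electrons, two protons) without touching the aryl ketone, the acid or the alkene, giving the C11/C12/C14 triol with the C14 hydroxyl hydrogen-bonded to the C7 ketone.

Compound list
1 | cyclohex-2-en-1-one | O=C1C=CCCC1 | starting material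
2 | 2-iodocyclohex-2-en-1-one | O=C1C(I)=CCCC1 | intermediate
3 | tert-butyl(dimethyl)(prop-2-en-1-yloxy)silane (allyl TBS ether) | C=CCO[Si](C)(C)C(C)(C)C | starting material
4 | 9-[3-(tert-butyldimethylsilyloxy)propyl]-9-borabicyclo[3.3.1]nonane (formed in situ) | CC(C)(C)[Si](C)(C)OCCCB1C2CCCC1CCC2 | intermediate
5 | 2-[3-(tert-butyldimethylsilyloxy)propyl]cyclohex-2-en-1-one | O=C1CCCC=C1CCCO[Si](C)(C)C(C)(C)C | intermediate
6 | isopropenylmagnesium bromide | C=C(C)[Mg]Br | starting material
7 | bromomagnesium enolate from 5, 5S (formed in situ) | C=C(C)[C@@H]1CCCC(O[Mg]Br)=C1CCCO[Si](C)(C)C(C)(C)C | intermediate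
8 | (2R,3S)-2-[3-(tert-butyldimethylsilyloxy)propyl]-2-methyl-3-(prop-1-en-2-yl)cyclohexan-1-one | C=C(C)[C@@H]1CCCC(=O)[C@]1(C)CCCO[Si](C)(C)C(C)(C)C | intermediate
9 | trimethylsilyl enol ether of 8, C8=C9 (formed in situ) | C=C(C)[C@@H]1CCC=C(O[Si](C)(C)C)[C@]1(C)CCCO[Si](C)(C)C(C)(C)C | intermediate
10 | (5S,6R)-6-[3-(tert-butyldimethylsilyloxy)propyl]-6-methyl-5-(prop-1-en-2-yl)cyclohex-2-en-1-one | C=C(C)[C@@H]1CC=CC(=O)[C@]1(C)CCCO[Si](C)(C)C(C)(C)C | intermediate
11 | (2R,3S,5R)-2-[3-(tert-butyldimethylsilyloxy)propyl]-2-methyl-3-(prop-1-en-2-yl)-5-(4,4,5,5-tetramethyl-1,3,2-dioxaborolan-2-yl)cyclohexan-1-one (formed in situ) | C=C(C)[C@@H]1C[C@@H](B2OC(C)(C)C(C)(C)O2)CC(=O)[C@]1(C)CCCO[Si](C)(C)C(C)(C)C | intermediate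
12 | (2R,3S,5R)-2-[3-(tert-butyldimethylsilyloxy)propyl]-5-hydroxy-2-methyl-3-(prop-1-en-2-yl)cyclohexan-1-one | C=C(C)[C@@H]1C[C@@H](O)CC(=O)[C@]1(C)CCCO[Si](C)(C)C(C)(C)C | intermediate
13 | (2R,3S,5R)-5-(tert-butyldimethylsilyloxy)-2-[3-(tert-butyldimethylsilyloxy)propyl]-2-methyl-3-(prop-1-en-2-yl)cyclohexan-1-one | C=C(C)[C@@H]1C[C@@H](O[Si](C)(C)C(C)(C)C)CC(=O)[C@]1(C)CCCO[Si](C)(C)C(C)(C)C | intermediate
14 | potassium enolate of 13 (formed in situ) | C=C(C)[C@@H]1C[C@@H](O[Si](C)(C)C(C)(C)C)C=C(O[K])[C@]1(C)CCCO[Si](C)(C)C(C)(C)C | intermediate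
15 | (3R,5S,6R)-3-(tert-butyldimethylsilyloxy)-6-[3-(tert-butyldimethylsilyloxy)propyl]-6-methyl-5-(prop-1-en-2-yl)cyclohex-1-en-1-yl trifluoromethanesulfonate | C=C(C)[C@@H]1C[C@@H](O[Si](C)(C)C(C)(C)C)C=C(OS(=O)(=O)C(F)(F)F)[C@]1(C)CCCO[Si](C)(C)C(C)(C)C | intermediate
16 | [(3R,5S,6R)-3-(tert-butyldimethylsilyloxy)-6-[3-(tert-butyldimethylsilyloxy)propyl]-6-methyl-5-(prop-1-en-2-yl)cyclohex-1-en-1-yl]trimethylstannane | C=C(C)[C@@H]1C[C@@H](O[Si](C)(C)C(C)(C)C)C=C([Sn](C)(C)C)[C@]1(C)CCCO[Si](C)(C)C(C)(C)C | intermediate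
17 | hexacarbonylchromium | O=C=[Cr](=C=O)(=C=O)(=C=O)(=C=O)=C=O | starting material
18 | alkenyllithium from 16 (formed in situ) | C=C(C)[C@@H]1C[C@@H](O[Si](C)(C)C(C)(C)C)C=C([Li])[C@]1(C)CCCO[Si](C)(C)C(C)(C)C | intermediate
19 | lithium acyl(pentacarbonyl)chromate (formed in situ) | C=C(C)[C@@H]1C[C@@H](O[Si](C)(C)C(C)(C)C)C=C(C(O[Li])=[Cr](=C=O)(=C=O)(=C=O)(=C=O)=C=O)[C@]1(C)CCCO[Si](C)(C)C(C)(C)C | intermediate
20 | pentacarbonyl{methoxy[(3R,5S,6R)-3-(tert-butyldimethylsilyloxy)-6-[3-(tert-butyldimethylsilyloxy)propyl]-6-methyl-5-(prop-1-en-2-yl)cyclohex-1-en-1-yl]methylidene}chromium | C=C(C)[C@@H]1C[C@@H](O[Si](C)(C)C(C)(C)C)C=C(C(OC)=[Cr](=C=O)(=C=O)(=C=O)(=C=O)=C=O)[C@]1(C)CCCO[Si](C)(C)C(C)(C)C | intermediate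
21 | 3-methylbut-1-yne | CC(C)C#C | starting material
22 | tricarbonyl(η6-arene)chromium complex of 23, chromium on ring C (formed in situ) | C=C(C)[C@@H]1C[C@@H](O[Si](C)(C)C(C)(C)C)c2c(O)c(C(C)C)cc(OC)c2[C@]1(C)CCCO[Si](C)(C)C(C)(C)C.[Cr].[C-]#[O+].[C-]#[O+].[C-]#[O+] | intermediate
23 | (5R,6S,8R)-8-(tert-butyldimethylsilyloxy)-5-[3-(tert-butyldimethylsilyloxy)propyl]-4-methoxy-5-methyl-2-(propan-2-yl)-6-(prop-1-en-2-yl)-5,6,7,8-tetrahydronaphthalen-1-ol | C=C(C)[C@@H]1C[C@@H](O[Si](C)(C)C(C)(C)C)c2c(O)c(C(C)C)cc(OC)c2[C@]1(C)CCCO[Si](C)(C)C(C)(C)C | intermediate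
24 | (5R,6S,8R)-8-(tert-butyldimethylsilyloxy)-5-[3-(tert-butyldimethylsilyloxy)propyl]-5-methyl-2-(propan-2-yl)-6-(prop-1-en-2-yl)-5,6,7,8-tetrahydronaphthalene-1,4-dione | C=C(C)[C@@H]1C[C@@H](O[Si](C)(C)C(C)(C)C)C2=C(C(=O)C=C(C(C)C)C2=O)[C@]1(C)CCCO[Si](C)(C)C(C)(C)C | intermediate
25 | (5R,6S,8R)-8-(tert-butyldimethylsilyloxy)-5-[3-(tert-butyldimethylsilyloxy)propyl]-5-methyl-3-(morpholin-4-yl)-2-(propan-2-yl)-6-(prop-1-en-2-yl)-5,6,7,8-tetrahydronaphthalene-1,4-dione | C=C(C)[C@@H]1C[C@@H](O[Si](C)(C)C(C)(C)C)C2=C(C(=O)C(N3CCOCC3)=C(C(C)C)C2=O)[C@]1(C)CCCO[Si](C)(C)C(C)(C)C | intermediate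
26 | (5R,6S,8R)-8-(tert-butyldimethylsilyloxy)-5-[3-(tert-butyldimethylsilyloxy)propyl]-3-hydroxy-5-methyl-2-(propan-2-yl)-6-(prop-1-en-2-yl)-5,6,7,8-tetrahydronaphthalene-1,4-dione | C=C(C)[C@@H]1C[C@@H](O[Si](C)(C)C(C)(C)C)C2=C(C(=O)C(O)=C(C(C)C)C2=O)[C@]1(C)CCCO[Si](C)(C)C(C)(C)C | intermediate
27 | (5R,6S,8R)-3,8-dihydroxy-5-(3-hydroxypropyl)-5-methyl-2-(propan-2-yl)-6-(prop-1-en-2-yl)-5,6,7,8-tetrahydronaphthalene-1,4-dione | C=C(C)[C@@H]1C[C@@H](O)C2=C(C(=O)C(O)=C(C(C)C)C2=O)[C@]1(C)CCCO | intermediate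
28 | 3-[(1R,2S)-7-hydroxy-1-methyl-4,5,8-trioxo-6-(propan-2-yl)-2-(prop-1-en-2-yl)-1,2,3,4,5,8-hexahydronaphthalen-1-yl]propanoic acid | C=C(C)[C@@H]1CC(=O)C2=C(C(=O)C(O)=C(C(C)C)C2=O)[C@]1(C)CCC(=O)O | intermediate
29 | 3-[(1R,2S)-5,7,8-trihydroxy-1-methyl-4-oxo-6-(propan-2-yl)-2-(prop-1-en-2-yl)-1,2,3,4-tetrahydronaphthalen-1-yl]propanoic acid (CNP0198818.2) | C=C(C)[C@@H]1CC(=O)c2c(O)c(C(C)C)c(O)c(O)c2[C@]1(C)CCC(=O)O | target

Total step count: 16.
Longest linear sequence: 16 steps (1 to 29; compounds 3, 6, 17 and 21 enter as purchased materials).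

Steps most likely to fail

1. Step 3. What may go wrong: poor facial selectivity of an sp2 Grignard reagent in the copper-catalysed addition, and sluggish or unselective methylation of the magnesium enolate (proton transfer to C8, O-alkylation). The fallback sets out from enone 5 and changes both the nucleophile and the way the enolate is used. Isopropenyl(dimethyl)aluminium F1 (from 2-bromopropene by bromine–lithium exchange with t-BuLi and transmetalation with Me2AlCl) would be added under monovalent copper thiophene-2-carboxylate and a chiral phosphoramidite ligand in Et2O at −30 °C. The aluminium enolate would be trapped with TMSOTf as the trimethylsilyl enol ether F2, which is isolated. MeLi in THF would then release the lithium enolate F3, and methylation with MeI in THF–DMPU, anti to the isopropenyl group, would come back to the route at ketone 8.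

2. Step 10. What may go wrong: decomposition or diversion of the hindered carbene complex (cyclobutenone or furan formation, loss of the C7 silyloxy group from the ortho-hydroxybenzyl ether) before ring C closes. The fallback sets out from stannane 16 and builds ring C by a Moore rearrangement instead. Tin–lithium exchange to alkenyllithium 18 and addition at −78 °C to 3-isopropyl-4-methoxycyclobut-3-ene-1,2-dione F4 (a known reagent, two operations from dimethyl squarate) would give the 4-alkenyl-4-hydroxycyclobutenone F5, by attack at the carbonyl next to the methoxy-bearing carbon. Thermolysis in toluene at 110 °C (4π ring opening to a dienylketene, 6π closure onto C8) would give the 12-methoxy hydroquinone F6, which Ag2O would oxidise to the 12-methoxyquinone F7. Hydrolysis of this vinylogous ester with dilute aqueous NaOH in THF–MeOH would come back to the route at hydroxyquinone 26, so that steps 9 to 13 are bypassed.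

3. Step 12. What may go wrong: slow conjugate addition at C12 next to the isopropyl group, with base-induced tautomerisation of the quinone toward C7 competing. The fallback sets out from quinone 24 and installs oxygen directly. Nucleophilic epoxidation of the C12=C13 bond with tBuOOH and DBU in CH2Cl2 at 0 °C would give the epoxyquinone F8. Brief treatment with H2SO4 adsorbed on silica gel in CH2Cl2 (opening at C13, loss of the C12 hydrogen) would isomerise it and come back to the route at hydroxyquinone 26. Exposure to acid is kept short because of the isopropenyl group and the silyl ethers.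

Further compounds
F1 | step 3 | isopropenyl(dimethyl)aluminium | C=C(C)[Al](C)C
F2 | step 3 | (S)-tert-butyldimethyl{3-[6-(prop-1-en-2-yl)-2-(trimethylsilyloxy)cyclohex-1-en-1-yl]propoxy}silane | C=C(C)[C@@H]1CCCC(O[Si](C)(C)C)=C1CCCO[Si](C)(C)C(C)(C)C
F3 | step 3 | lithium enolate from F2 | C=C(C)[C@@H]1CCCC(O[Li])=C1CCCO[Si](C)(C)C(C)(C)C
F4 | step 10 | 3-isopropyl-4-methoxycyclobut-3-ene-1,2-dione | COC1=C(C(C)C)C(=O)C1=O
F5 | step 10 | 4-hydroxy-3-methoxy-2-isopropyl-4-[(3R,5S,6R)-3-(tert-butyldimethylsilyloxy)-6-[3-(tert-butyldimethylsilyloxy)propyl]-6-methyl-5-(prop-1-en-2-yl)cyclohex-1-en-1-yl]cyclobut-2-en-1-one (carbinol epimers) | C=C(C)[C@@H]1C[C@@H](O[Si](C)(C)C(C)(C)C)C=C(C2(O)C(OC)=C(C(C)C)C2=O)[C@]1(C)CCCO[Si](C)(C)C(C)(C)C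
F6 | step 10 | (5R,6S,8R)-8-(tert-butyldimethylsilyloxy)-5-[3-(tert-butyldimethylsilyloxy)propyl]-3-methoxy-5-methyl-2-(propan-2-yl)-6-(prop-1-en-2-yl)-5,6,7,8-tetrahydronaphthalene-1,4-diol | C=C(C)[C@@H]1C[C@@H](O[Si](C)(C)C(C)(C)C)c2c(O)c(C(C)C)c(OC)c(O)c2[C@]1(C)CCCO[Si](C)(C)C(C)(C)C
F7 | step 10 | (5R,6S,8R)-8-(tert-butyldimethylsilyloxy)-5-[3-(tert-butyldimethylsilyloxy)propyl]-3-methoxy-5-methyl-2-(propan-2-yl)-6-(prop-1-en-2-yl)-5,6,7,8-tetrahydronaphthalene-1,4-dione | C=C(C)[C@@H]1C[C@@H](O[Si](C)(C)C(C)(C)C)C2=C(C(=O)C(OC)=C(C(C)C)C2=O)[C@]1(C)CCCO[Si](C)(C)C(C)(C)C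
F8 | step 12 | C12,C13-epoxide of quinone 24 (epoxide epimers) | C=C(C)[C@@H]1C[C@@H](O[Si](C)(C)C(C)(C)C)C2=C(C(=O)C3OC3(C(C)C)C2=O)[C@]1(C)CCCO[Si](C)(C)C(C)(C)C
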